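**Plan**

Chain labels: C1 = ketone carbon, C2 = stereocentre, C3 = diarylmethine. Enabling feature: C3 holds one H and two equivalent 4-hydroxyphenyl rings joined through their para carbons, so it is a masked formyl carbon. Its neighbour C2 lies between the C1 aryl ketone and chromone C3 and passes readily through an enol.
Cuts: first the two O-protecting groups (benzyl on O7, methyl on the ortho oxygen of the ketone ring). Then both C3–aryl bonds go at once, back to an α-hydroxymethylene ketone and two phenols.
Next the formyl carbon and chromone C2 are removed (both come from DMF dimethyl acetal), which opens the pyranone ring to a 1,4-diaryl-1,4-butanedione. Its central CH2–CH2 bond is cut to a methyl ketone and a bromomethyl ketone.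
Forward: chain joined first under non-acidic conditions, ortho phenol freed, pyranone ring closed and C2 aminomethylenated in one operation, hydrolysis, three-component arylation, global ether cleavage. All benzene rings are bought.
Stereochemistry: C2 is the only stereocentre. It is set as R by catalyst-controlled protonation of the enol that the second arylation leaves behind.

Key step: step 5

Assumption: the sense of induction of the chiral acid on this new substrate class cannot be predicted, so the catalyst enantiomer that gives the R ketone is to be chosen by screening.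

**Step 1**
Reactants: 1 1-[2,4-bis(benzyloxy)phenyl]ethanone; 2 2-bromo-1-(2,4-dimethoxyphenyl)ethanone
Product: 3 1-[2,4-bis(benzyloxy)phenyl]-4-(2,4-dimethoxyphenyl)butane-1,4-dione
Conditions: ZnCl2 (2 equiv), Et2NH, t-BuOH, toluene, rt, 1 in 1.5-fold excess; dilute H2SO4 work-up
Reagents that add atoms: none
Why: The zinc-enolate coupling of a methyl ketone with a bromomethyl ketone (ZnCl2–amine–tert-butanol 1,4-diketone synthesis) is a proven route to unsymmetrical 1,4-diaryl-1,4-butanediones, it avoids the acid of a Friedel–Crafts assembly that would dehydrate the dione to a 2,5-diarylfuran (Paal–Knorr), and all phenol oxygens are capped so that 2 cannot O-alkylate.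

**Step 2**
Reactants: 3 1-[2,4-bis(benzyloxy)phenyl]-4-(2,4-dimethoxyphenyl)butane-1,4-dione
Product: 4 1-[4-(benzyloxy)-2-hydroxyphenyl]-4-(2,4-dimethoxyphenyl)butane-1,4-dione
Conditions: MgBr2·OEt2 (3 equiv), toluene–Et2O, 80 °C; 1 M HCl work-up
Reagents that add atoms: none
Why: In this chelation-controlled ether cleavage MgBr2 binds the ketone and the ortho ether oxygen in a six-membered chelate and bromide removes the benzylic group, whereas the para benzyl ether has no chelate and the ortho methyl ether of the other ring, lacking a benzylic carbon, should resist bromide under these conditions.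

**Step 3**
Reactants: 4 1-[4-(benzyloxy)-2-hydroxyphenyl]-4-(2,4-dimethoxyphenyl)butane-1,4-dione
Product: 7 (E)-2-[7-(benzyloxy)-4-oxochromen-3-yl]-3-(dimethylamino)-1-(2,4-dimethoxyphenyl)prop-2-en-1-one, via open enaminone 5 (not isolated), via phenacylchromone 6 (not isolated)
Conditions: Me2NCH(OMe)2 (6 equiv), toluene, 105 °C, N2 sweep
Reagents that add atoms: N,N-dimethylformamide dimethyl acetal, COC(OC)N(C)C
Why: This is enaminone formation with an amide acetal as in the deoxybenzoin-to-isoflavone synthesis: the CH2 next to the hydrogen-bonded 2-hydroxyaryl ketone condenses first, the phenol displaces dimethylamine by addition–elimination to close the pyranone ring, and the remaining CH2, activated by the aryl ketone and the chromonyl group, is aminomethylenated by the excess reagent under neutral conditions.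

**Step 4**
Reactants: 7 (E)-2-[7-(benzyloxy)-4-oxochromen-3-yl]-3-(dimethylamino)-1-(2,4-dimethoxyphenyl)prop-2-en-1-one
Product: 8 (Z)-2-[7-(benzyloxy)-4-oxochromen-3-yl]-3-hydroxy-1-(2,4-dimethoxyphenyl)prop-2-en-1-one
Conditions: 1 M HCl, THF, 0 °C to rt, short contact time
Reagents that add atoms: water, O
Why: Mild acid hydrolysis of a vinylogous amide should give the β-keto aldehyde, which rests as the Z enol chelated to the C1 carbonyl, while the chromone and both ether types are inert to cold dilute acid and the 2-methoxy group leaves no phenol that could cyclise onto the formyl carbon.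

**Step 5**
Reactants: 8 (Z)-2-[7-(benzyloxy)-4-oxochromen-3-yl]-3-hydroxy-1-(2,4-dimethoxyphenyl)prop-2-en-1-one; 9 phenol (two molecules are incorporated)
Product: 12 (R)-2-[7-(benzyloxy)-4-oxochromen-3-yl]-1-(2,4-dimethoxyphenyl)-3,3-bis(4-hydroxyphenyl)propan-1-one, via enone 10 (not isolated), via enol 11 (not isolated)
Conditions: 9 (8 equiv), 3,3'-bis(2,4,6-triisopropylphenyl)-1,1'-binaphthalene-2,2'-diyl N-(trifluoromethylsulfonyl)phosphoramide (10 mol %, whichever enantiomer leads to the R ketone), 5 Å MS, toluene, 0 °C to rt; NaHCO3 quench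
Reagents that add atoms: none
Why: Proposed new method: the chiral acid activates the aldehyde tautomer of 8, the para carbon of a first phenol attacks C3 and water is lost to give enone 10, whose O-protonated form is a 4-hydroxybenzyl cation of quinone-methide character that a second phenol attacks at C3 through its para carbon, leaving enol 11 hydrogen-bonded to the chiral anion. The closest known reaction types are the acid-catalysed bisphenol condensation of aldehydes with phenol, chiral-acid additions to para-quinone methides generated in situ, and chiral phosphoric acid Friedel–Crafts conjugate addition followed by enantioselective protonation; their merger on a β-keto aldehyde with plain phenol has not been shown. The step forms no ring. C2 is the only new stereocenter, since the two aryl groups on C3 are the same, and it is set when the catalyst, acting as a proton shuttle between the enol oxygen and C2, delivers its proton to one face of the C1=C2 bond of 11, whose Z geometry is held by the hydrogen bond from the enol OH to the chromone C4 carbonyl. The step needs para attack twice, which the crowding of C3 by the fully substituted C2 and the 3,3'-aryl walls of the catalyst should secure, and it needs the formyl carbon to stay open, which the 2-methoxy group on the ketone ring secures by leaving no phenol to close a second chromone, while the excess of 9 keeps the phenol rings of 12 from competing. The N-triflyl phosphoramide replaces the parent phosphoric acid because phenol is a weak π-nucleophile, phenol itself is too weak an acid to protonate 11 in an achiral background, and the run is quenched at full conversion so that acid-mediated re-enolisation cannot erode the ee.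

**Step 6**
Reactants: 12 (R)-2-[7-(benzyloxy)-4-oxochromen-3-yl]-1-(2,4-dimethoxyphenyl)-3,3-bis(4-hydroxyphenyl)propan-1-one
Product: 14 (R)-1-(2-hydroxy-4-methoxyphenyl)-2-(7-hydroxy-4-oxochromen-3-yl)-3,3-bis(4-hydroxyphenyl)propan-1-one, via debenzylated ketone 13 (not isolated)
Conditions: BCl3 (8 equiv), C6HMe5 (3 equiv), CH2Cl2, −78 to 0 °C; cold water quench
Reagents that add atoms: none
Why: In this boron trichloride ether cleavage the benzyl ether should fall at −78 °C with pentamethylbenzene as cation trap, and on warming the six-membered boron chelate between the C1 ketone and the ortho methoxy oxygen directs chloride to that methyl group only, so the para methoxy group stays and C2 should hold its configuration because enolisation to a crowded tetrasubstituted enol is slow at or below 0 °C.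

**Compound list**

1 | 1-[2,4-bis(benzyloxy)phenyl]ethanone | CC(=O)c1ccc(OCc2ccccc2)cc1OCc1ccccc1 | starting material
2 | 2-bromo-1-(2,4-dimethoxyphenyl)ethanone | COc1ccc(C(=O)CBr)c(OC)c1 | starting material
3 | 1-[2,4-bis(benzyloxy)phenyl]-4-(2,4-dimethoxyphenyl)butane-1,4-dione | COc1ccc(C(=O)CCC(=O)c2ccc(OCc3ccccc3)cc2OCc2ccccc2)c(OC)c1 | intermediate
4 | 1-[4-(benzyloxy)-2-hydroxyphenyl]-4-(2,4-dimethoxyphenyl)butane-1,4-dione | COc1ccc(C(=O)CCC(=O)c2ccc(OCc3ccccc3)cc2O)c(OC)c1 | intermediate
5 | (E)-1-[4-(benzyloxy)-2-hydroxyphenyl]-2-[(dimethylamino)methylidene]-4-(2,4-dimethoxyphenyl)butane-1,4-dione (open enaminone, not isolated) | CN(C)/C=C(/C(=O)c1ccc(OCc2ccccc2)cc1O)CC(=O)c1ccc(OC)cc1OC | intermediate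
6 | 7-(benzyloxy)-3-[2-(2,4-dimethoxyphenyl)-2-oxoethyl]chromen-4-one (phenacylchromone, not isolated) | COc1ccc(C(=O)Cc2coc3cc(OCc4ccccc4)ccc3c2=O)c(OC)c1 | intermediate
7 | (E)-2-[7-(benzyloxy)-4-oxochromen-3-yl]-3-(dimethylamino)-1-(2,4-dimethoxyphenyl)prop-2-en-1-one | COc1ccc(C(=O)/C(=C/N(C)C)c2coc3cc(OCc4ccccc4)ccc3c2=O)c(OC)c1 | intermediate
8 | (Z)-2-[7-(benzyloxy)-4-oxochromen-3-yl]-3-hydroxy-1-(2,4-dimethoxyphenyl)prop-2-en-1-one | COc1ccc(C(=O)/C(=C\O)c2coc3cc(OCc4ccccc4)ccc3c2=O)c(OC)c1 | intermediate
9 | phenol | Oc1ccccc1 | starting material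
10 | (E)-2-[7-(benzyloxy)-4-oxochromen-3-yl]-1-(2,4-dimethoxyphenyl)-3-(4-hydroxyphenyl)prop-2-en-1-one (enone, not isolated) | COc1ccc(C(=O)/C(=C/c2ccc(O)cc2)c2coc3cc(OCc4ccccc4)ccc3c2=O)c(OC)c1 | intermediate
11 | (Z)-2-[7-(benzyloxy)-4-oxochromen-3-yl]-1-(2,4-dimethoxyphenyl)-3,3-bis(4-hydroxyphenyl)prop-1-en-1-ol (enol, not isolated) | COc1ccc(/C(O)=C(/c2coc3cc(OCc4ccccc4)ccc3c2=O)C(c2ccc(O)cc2)c2ccc(O)cc2)c(OC)c1 | intermediate
12 | (R)-2-[7-(benzyloxy)-4-oxochromen-3-yl]-1-(2,4-dimethoxyphenyl)-3,3-bis(4-hydroxyphenyl)propan-1-one | COc1ccc(C(=O)[C@@H](c2coc3cc(OCc4ccccc4)ccc3c2=O)C(c2ccc(O)cc2)c2ccc(O)cc2)c(OC)c1 | intermediate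
13 | (R)-1-(2,4-dimethoxyphenyl)-2-(7-hydroxy-4-oxochromen-3-yl)-3,3-bis(4-hydroxyphenyl)propan-1-one (in the flask as its boron aryloxide, not isolated) | COc1ccc(C(=O)[C@@H](c2coc3cc(O)ccc3c2=O)C(c2ccc(O)cc2)c2ccc(O)cc2)c(OC)c1 | intermediate
14 | (R)-1-(2-hydroxy-4-methoxyphenyl)-2-(7-hydroxy-4-oxochromen-3-yl)-3,3-bis(4-hydroxyphenyl)propan-1-one | COc1ccc(C(=O)[C@@H](c2coc3cc(O)ccc3c2=O)C(c2ccc(O)cc2)c2ccc(O)cc2)c(O)c1 | target

Total step count: 6. Longest linear sequence: 6 steps (from 1 or 2 to 14).

**Steps most likely to fail**

**Step 5.**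
- What may go wrong:
  - C-arylation by the weakly nucleophilic phenol may be sluggish.
  - Ortho attack may occur, followed by hemiketalisation onto the C1 ketone.
  - Acid may promote attack of the formyl or enol oxygen on chromone C2, with opening of the pyranone ring.
  - Facial selectivity in the protonation may be poor.
  - The ee may erode through re-enolisation.
- Fallback: it uses known chemistry, sets out from 4 and returns at 12.
  - It forms the C2–C3 bond instead of the C3–aryl bonds, so both para positions are preset, and it draws the configuration from resolution.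
  - One equivalent of Me2NCH(OMe)2 (toluene, 80 °C) should stop at phenacylchromone 6, which is isolated.
  - Commercial 4,4'-dihydroxybenzophenone is reduced (NaBH4, MeOH) to bis(4-hydroxyphenyl)methanol F1.
  - Acid-catalysed SN1-type alkylation of the enolisable ketone 6 with this electron-rich benzhydrol (TsOH·H2O 10 mol %, MeNO2–CH2Cl2, rt) is a known way to benzhydrylate carbonyl compounds through the stabilised diarylmethyl cation. It should give rac-2-[7-(benzyloxy)-4-oxochromen-3-yl]-1-(2,4-dimethoxyphenyl)-3,3-bis(4-hydroxyphenyl)propan-1-one F2.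
  - Preparative HPLC on a polysaccharide chiral phase delivers 12.
  - The antipode (S)-2-[7-(benzyloxy)-4-oxochromen-3-yl]-1-(2,4-dimethoxyphenyl)-3,3-bis(4-hydroxyphenyl)propan-1-one F3 is racemised with Et3N in THF and fed back.

**Step 6.**
- What may go wrong:
  - Configuration at C2 may be lost through a boron enolate.
  - The free phenol rings may be C-benzylated.
  - The para methoxy group may be cleaved as well.
  - Acid may induce retro-Friedel–Crafts loss of a hydroxyphenyl ring.
- Fallback: it sets out from 12 and returns at 14.
  - The two cleavages are separated and no boron Lewis acid or HCl meets the stereocentre.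
  - Hydrogenolysis (H2 1 atm, Pd/C, EtOAc–MeOH, rt, stopped after one equivalent of H2) gives 13 as an isolated compound.
  - Chelate-directed SN2 demethylation by iodide (MgI2·OEt2, toluene–Et2O, 60 °C) then removes only the methyl group ortho to the ketone.

**Step 1.**
- What may go wrong:
  - Addition of the zinc enolate to the electron-rich, ortho-substituted partner 2 may be slow.
  - Et2NH may aminate 2.
  - Either ketone may self-condense.
- Fallback: it sets out from 1 and 2 and returns at 3 by the classical β-keto ester sequence.
  - Claisen-type C-acylation of 1 (NaH, dimethyl carbonate, THF, reflux) gives methyl 3-[2,4-bis(benzyloxy)phenyl]-3-oxopropanoate F4.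
  - Alkylation of this soft enolate with 2 (K2CO3, acetone, rt) gives methyl 2-[2,4-bis(benzyloxy)benzoyl]-4-(2,4-dimethoxyphenyl)-4-oxobutanoate F5.
  - Krapcho demethoxycarbonylation (LiCl, wet DMSO, 130 °C) gives 3.

**Further compounds**
F1 | step 5 | bis(4-hydroxyphenyl)methanol | OC(c1ccc(O)cc1)c1ccc(O)cc1
F2 | step 5 | rac-2-[7-(benzyloxy)-4-oxochromen-3-yl]-1-(2,4-dimethoxyphenyl)-3,3-bis(4-hydroxyphenyl)propan-1-one | COc1ccc(C(=O)C(c2coc3cc(OCc4ccccc4)ccc3c2=O)C(c2ccc(O)cc2)c2ccc(O)cc2)c(OC)c1
F3 | step 5 | (S)-2-[7-(benzyloxy)-4-oxochromen-3-yl]-1-(2,4-dimethoxyphenyl)-3,3-bis(4-hydroxyphenyl)propan-1-one | COc1ccc(C(=O)[C@H](c2coc3cc(OCc4ccccc4)ccc3c2=O)C(c2ccc(O)cc2)c2ccc(O)cc2)c(OC)c1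
F0 | step 6 | none | none
F4 | step 1 | methyl 3-[2,4-bis(benzyloxy)phenyl]-3-oxopropanoate | COC(=O)CC(=O)c1ccc(OCc2ccccc2)cc1OCc1ccccc1
F5 | step 1 | methyl 2-[2,4-bis(benzyloxy)benzoyl]-4-(2,4-dimethoxyphenyl)-4-oxobutanoate (racemic) | COC(=O)C(CC(=O)c1ccc(OC)cc1OC)C(=O)c1ccc(OCc2ccccc2)cc1OCc1ccccc1
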